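**Retrosynthetic overview**
Rings are lettered A (2-aryloxyphloroglucinol end) to E (3,4,5-trihydroxyphenoxy end) and are joined by four diaryl ethers (carbon 2 of ring A to carbon 1 of ring B, carbon 4 of ring B to carbon 3 of ring C, carbon 2 of ring C to carbon 1 of ring D, carbon 4 of ring D to carbon 1 of ring E); the last step is the twelvefold O-demethylation of the dodecamethyl ether.
The ether between rings C and D is cut first (Ullmann coupling of the hindered A–B–C phenol with a D–E aryl bromide, itself from a Chan–Lam coupling that makes the ether between rings D and E), then the ether between rings B and C (SNAr of the ring B phenol on 2-fluoro-4,6-dimethoxybenzaldehyde, whose formyl carbon becomes the hydroxyl at carbon 2 of ring C by Baeyer–Villiger oxidation).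
The strategy rests on ring A: its ether carbon (carbon 2) lies between the hydroxylated carbons 1 and 3 and the third hydroxyl sits at carbon 5, the pattern of a malonate (carbons 1, 2 and 3) condensed with an acetonedicarboxylate (carbons 4, 5 and 6).
Ring A is therefore cut at the bond between its carbons 1 and 6 and at the bond between its carbons 3 and 4: [3+3] double Claisen benzannulation of a dimethyl 2-aryloxymalonate that already carries ring B on oxygen, followed by loss of the two ester groups.
Ring order: ring B is bought (syringaldehyde), ring A is the only ring built (step 4), ring C is attached in step 9 and the preformed D–E unit in step 12; the target has no stereocentre.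

Key step: step 4

Remark: the phenolic oxygens of the target are carried as methyl ethers (those of ring A from step 6 on); only the oxygen at carbon 4 of ring B is masked differently (as a benzyl ether) until ring A is in place.

**Route**

Step 1
Reactants: 1 syringaldehyde (4-hydroxy-3,5-dimethoxybenzaldehyde)
Product: 2 4-(benzyloxy)-3,5-dimethoxybenzaldehyde
Conditions: BnBr, K2CO3, DMF, 60 °C
Reagents that add atoms: benzyl bromide, BrCc1ccccc1
Why: Williamson ether synthesis, in which the phenoxide (acidified by the para formyl group) should be O-alkylated cleanly by the benzylic bromide.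

Step 2
Reactants: 2 4-(benzyloxy)-3,5-dimethoxybenzaldehyde
Product: 4 4-(benzyloxy)-3,5-dimethoxyphenol, via aryl formate 3 (not isolated)
Conditions: mCPBA, CH2Cl2, 0 °C → rt; aq. NaHCO3 wash; then K2CO3 (cat.), MeOH, rt
Reagents that add atoms: 3-chloroperoxybenzoic acid (mCPBA), O=C(OO)c1cccc(Cl)c1
Why: Baeyer–Villiger oxidation, in which the electron-rich aryl group migrates in preference to hydrogen, followed by base-catalysed methanolysis of the formate.

Step 3
Reactants: 4 4-(benzyloxy)-3,5-dimethoxyphenol; 5 dimethyl chloromalonate (dimethyl 2-chloropropanedioate)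
Product: 6 dimethyl 2-[4-(benzyloxy)-3,5-dimethoxyphenoxy]malonate
Conditions: K2CO3, acetone, reflux
Reagents that add atoms: none
Why: Williamson-type SN2 O-alkylation of a phenoxide by an α-halomalonate, using the chloride because a bromomalonate could transfer bromine to so electron-rich a phenoxide.

Step 4
Reactants: 6 dimethyl 2-[4-(benzyloxy)-3,5-dimethoxyphenoxy]malonate; 7 dimethyl 1,3-acetonedicarboxylate (dimethyl 3-oxopentanedioate)
Product: 9 dimethyl 5-[4-(benzyloxy)-3,5-dimethoxyphenoxy]-2,4,6-trihydroxyisophthalate, via diketo triester 8 (not isolated)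
Conditions: 7 + NaOMe (1.0 equiv), MeOH, rt; add 6, toluene, distil off MeOH, 110 °C; then NaOMe (1.5 equiv), 110 °C; 1 M HCl work-up
Reagents that add atoms: none
Why: Proposed new method: the sodium enolate of 7 should attack one ester carbonyl of 6 (intermolecular Claisen C-acylation, forming the bond between carbons 1 and 6 of ring A) to give diketo triester 8, and after the second charge of base the remaining CH2 of 8 should attack the second malonate ester in an intramolecular Claisen (Dieckmann-type) acyl substitution (forming the bond between carbons 3 and 4 of ring A). This closes ring A, the only ring formed, in a 6-exo-trig mode, and the cyclohexane-1,3,5-trione enolises to the benzenetriol, whose polyanion is the thermodynamic sink. The closest known reaction types are the alkoxide-mediated condensation of dialkyl malonates with dialkyl acetonedicarboxylates to phloroglucinol dicarboxylates and the NaOMe-mediated double acyl substitution of 2-aryloxymalonates by amidines to 5-aryloxypyrimidine-4,6-diols, which shows that both esters of an aryloxymalonate stay electrophilic under methoxide. No stereocentre is formed. The step needs ring closure through carbon and not through enol oxygen (benzene versus 4-hydroxy-2-pyranone) and cross-condensation in preference to self-condensation of 7; the first should be secured by equilibrating methoxide, which reopens O-acyl products but not the aromatic polyanion, and the second by charging 7 as its preformed mono-enolate (no free ketone) against neutral 6 and adding the second base charge only after 6 is consumed. The aryloxy-bearing carbon of 6 never has to act as a nucleophile, so the di-ortho-substituted ether from carbon 2 of ring A to ring B enters the ring without any aryl C–O coupling.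

Step 5
Reactants: 9 dimethyl 5-[4-(benzyloxy)-3,5-dimethoxyphenoxy]-2,4,6-trihydroxyisophthalate
Product: 11 2-[4-(benzyloxy)-3,5-dimethoxyphenoxy]benzene-1,3,5-triol, via isophthalic diacid 10 (not isolated)
Conditions: 2 M NaOH, H2O–dioxane, reflux, N2; then 2 M HCl, 60 °C
Reagents that add atoms: none
Why: Ester saponification followed by decarboxylation, which 2,4,6-trihydroxybenzoic acids undergo readily through their keto tautomers (β-keto acid decarboxylation), while the benzyl, methyl and diaryl ethers are inert to aqueous base and dilute acid.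

Step 6
Reactants: 11 2-[4-(benzyloxy)-3,5-dimethoxyphenoxy]benzene-1,3,5-triol
Product: 12 2-[4-(benzyloxy)-3,5-dimethoxyphenoxy]-1,3,5-trimethoxybenzene
Conditions: Me2SO4, K2CO3, acetone, reflux, N2
Reagents that add atoms: dimethyl sulfate, COS(=O)(=O)OC
Why: Williamson O-methylation, where the hard sulfate electrophile with carbonate in acetone should favour O- over C-methylation of the phloroglucinol.

Step 7
Reactants: 12 2-[4-(benzyloxy)-3,5-dimethoxyphenoxy]-1,3,5-trimethoxybenzene
Product: 13 2,6-dimethoxy-4-(2,4,6-trimethoxyphenoxy)phenol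
Conditions: H2 (1 atm), 10% Pd/C, EtOAc–MeOH, rt
Reagents that add atoms: none
Why: Catalytic hydrogenolysis of the benzyl ether, which should free the hydroxyl at carbon 4 of ring B while methyl and diaryl ethers are untouched.

Step 8
Reactants: 14 1-fluoro-3,5-dimethoxybenzene
Product: 16 2-fluoro-4,6-dimethoxybenzaldehyde, via aryl iminium salt 15 (not isolated)
Conditions: POCl3, DMF, 0 → 70 °C; then H2O, 50 °C
Reagents that add atoms: N,N-dimethylformamide, CN(C)C=O; water, O
Why: Vilsmeier–Haack formylation, in which the chloroiminium ion should attack the position para to one methoxy and ortho to the other (next to fluorine) and not the more crowded position between the two methoxy groups, and hydrolysis of the iminium salt gives the aldehyde.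

Step 9
Reactants: 13 2,6-dimethoxy-4-(2,4,6-trimethoxyphenoxy)phenol; 16 2-fluoro-4,6-dimethoxybenzaldehyde
Product: 17 2-[2,6-dimethoxy-4-(2,4,6-trimethoxyphenoxy)phenoxy]-4,6-dimethoxybenzaldehyde
Conditions: Cs2CO3, DMSO, 110 °C, N2
Reagents that add atoms: none
Why: Nucleophilic aromatic substitution (addition–elimination), in which the caesium phenoxide adds at the fluorine-bearing carbon ortho to the formyl group, which stabilises the Meisenheimer adduct, and the two methoxy groups are meta to the site of attack and so do not donate into it.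

Step 10
Reactants: 17 2-[2,6-dimethoxy-4-(2,4,6-trimethoxyphenoxy)phenoxy]-4,6-dimethoxybenzaldehyde
Product: 19 2-[2,6-dimethoxy-4-(2,4,6-trimethoxyphenoxy)phenoxy]-4,6-dimethoxyphenol, via aryl formate 18 (not isolated)
Conditions: mCPBA, CH2Cl2, 0 °C → rt; aq. NaHCO3 wash; then K2CO3 (cat.), MeOH, rt
Reagents that add atoms: 3-chloroperoxybenzoic acid (mCPBA), O=C(OO)c1cccc(Cl)c1
Why: Baeyer–Villiger oxidation, in which the 2,4,6-trioxygenated aryl group migrates in the Criegee adduct, and methanolysis of the formate turns the former formyl position into the hydroxyl at carbon 2 of ring C, with the oxygen at carbon 5 of ring C already methylated.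

Step 11
Reactants: 20 4-bromo-2,6-dimethoxyphenol; 21 (3,4,5-trimethoxyphenyl)boronic acid
Product: 22 5-bromo-1,3-dimethoxy-2-(3,4,5-trimethoxyphenoxy)benzene
Conditions: Cu(OAc)2 (20 mol %), pyridine, 4 Å molecular sieves, CH2Cl2, O2 (1 atm), rt
Reagents that add atoms: none
Why: Chan–Lam oxidative C–O coupling, in which the aryl group passes from boron to copper and reductive elimination from a trivalent copper aryl phenoxide forms the ether between carbon 4 of ring D and carbon 1 of ring E, while the C–Br bond does not react with copper acetate at room temperature.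

Step 12
Reactants: 19 2-[2,6-dimethoxy-4-(2,4,6-trimethoxyphenoxy)phenoxy]-4,6-dimethoxyphenol; 22 5-bromo-1,3-dimethoxy-2-(3,4,5-trimethoxyphenoxy)benzene
Product: 23 2-{2-[3,5-dimethoxy-4-(3,4,5-trimethoxyphenoxy)phenoxy]-3,5-dimethoxyphenoxy}-1,3-dimethoxy-5-(2,4,6-trimethoxyphenoxy)benzene (dodecamethyl ether of the target)
Conditions: CuI (10 mol %), picolinic acid (20 mol %), K3PO4, DMSO, 100 °C, Ar
Reagents that add atoms: none
Why: Ullmann-type diaryl ether coupling with picolinate-ligated monovalent copper, a system suited to di-ortho-substituted phenols when the aryl bromide has no ortho substituent, as in 22 (hydrogen at both carbons next to the bromine-bearing carbon).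

Step 13
Reactants: 23 dodecamethyl ether of the target
Product: 24 2-(4-{2-[3,5-dihydroxy-4-(3,4,5-trihydroxyphenoxy)phenoxy]-3,5-dihydroxyphenoxy}-3,5-dihydroxyphenoxy)benzene-1,3,5-triol (CNP0227069.0)
Conditions: BBr3 (excess), CH2Cl2, −78 °C → rt; then H2O, 0 °C; work-up under Ar
Reagents that add atoms: none
Why: Lewis acid cleavage of aryl methyl ethers, in which each methoxy oxygen binds BBr3 and bromide removes the methyl group by SN2, whereas the four diaryl ether oxygens carry no sp3 carbon and should stay intact.

**Compound list**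
1 | syringaldehyde (4-hydroxy-3,5-dimethoxybenzaldehyde) | COc1cc(C=O)cc(OC)c1O | starting material
2 | 4-(benzyloxy)-3,5-dimethoxybenzaldehyde | COc1cc(C=O)cc(OC)c1OCc1ccccc1 | intermediate
3 | 4-(benzyloxy)-3,5-dimethoxyphenyl formate (formed in situ) | COc1cc(OC=O)cc(OC)c1OCc1ccccc1 | intermediate
4 | 4-(benzyloxy)-3,5-dimethoxyphenol | COc1cc(O)cc(OC)c1OCc1ccccc1 | intermediate
5 | dimethyl chloromalonate | COC(=O)C(Cl)C(=O)OC | starting material
6 | dimethyl 2-[4-(benzyloxy)-3,5-dimethoxyphenoxy]malonate | COC(=O)C(Oc1cc(OC)c(OCc2ccccc2)c(OC)c1)C(=O)OC | intermediate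
7 | dimethyl 1,3-acetonedicarboxylate | COC(=O)CC(=O)CC(=O)OC | starting material
8 | dimethyl 2-{2-[4-(benzyloxy)-3,5-dimethoxyphenoxy]-3-methoxy-3-oxopropanoyl}-3-oxopentanedioate (formed in situ, mixture of tautomers) | COC(=O)CC(=O)C(C(=O)OC)C(=O)C(Oc1cc(OC)c(OCc2ccccc2)c(OC)c1)C(=O)OC | intermediate
9 | dimethyl 5-[4-(benzyloxy)-3,5-dimethoxyphenoxy]-2,4,6-trihydroxyisophthalate | COC(=O)c1c(O)c(Oc2cc(OC)c(OCc3ccccc3)c(OC)c2)c(O)c(C(=O)OC)c1O | intermediate
10 | 5-[4-(benzyloxy)-3,5-dimethoxyphenoxy]-2,4,6-trihydroxyisophthalic acid (formed in situ) | OC(=O)c1c(O)c(Oc2cc(OC)c(OCc3ccccc3)c(OC)c2)c(O)c(C(=O)O)c1O | intermediate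
11 | 2-[4-(benzyloxy)-3,5-dimethoxyphenoxy]benzene-1,3,5-triol | Oc1cc(O)c(Oc2cc(OC)c(OCc3ccccc3)c(OC)c2)c(O)c1 | intermediate
12 | 2-[4-(benzyloxy)-3,5-dimethoxyphenoxy]-1,3,5-trimethoxybenzene | COc1cc(OC)c(Oc2cc(OC)c(OCc3ccccc3)c(OC)c2)c(OC)c1 | intermediate
13 | 2,6-dimethoxy-4-(2,4,6-trimethoxyphenoxy)phenol | COc1cc(OC)c(Oc2cc(OC)c(O)c(OC)c2)c(OC)c1 | intermediate
14 | 1-fluoro-3,5-dimethoxybenzene | COc1cc(F)cc(OC)c1 | starting material
15 | N-[(2-fluoro-4,6-dimethoxyphenyl)methylidene]-N-methylmethanaminium dichlorophosphate (formed in situ) | C[N+](C)=Cc1c(F)cc(OC)cc1OC.[O-]P(=O)(Cl)Cl | intermediate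
16 | 2-fluoro-4,6-dimethoxybenzaldehyde | COc1cc(F)c(C=O)c(OC)c1 | intermediate
17 | 2-[2,6-dimethoxy-4-(2,4,6-trimethoxyphenoxy)phenoxy]-4,6-dimethoxybenzaldehyde | COc1cc(OC)c(Oc2cc(OC)c(Oc3cc(OC)cc(OC)c3C=O)c(OC)c2)c(OC)c1 | intermediate
18 | 2-[2,6-dimethoxy-4-(2,4,6-trimethoxyphenoxy)phenoxy]-4,6-dimethoxyphenyl formate (formed in situ) | COc1cc(OC)c(Oc2cc(OC)c(Oc3cc(OC)cc(OC)c3OC=O)c(OC)c2)c(OC)c1 | intermediate
19 | 2-[2,6-dimethoxy-4-(2,4,6-trimethoxyphenoxy)phenoxy]-4,6-dimethoxyphenol | COc1cc(OC)c(Oc2cc(OC)c(Oc3cc(OC)cc(OC)c3O)c(OC)c2)c(OC)c1 | intermediate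
20 | 4-bromo-2,6-dimethoxyphenol | COc1cc(Br)cc(OC)c1O | starting material
21 | (3,4,5-trimethoxyphenyl)boronic acid | COc1cc(B(O)O)cc(OC)c1OC | starting material
22 | 5-bromo-1,3-dimethoxy-2-(3,4,5-trimethoxyphenoxy)benzene | COc1cc(Br)cc(OC)c1Oc1cc(OC)c(OC)c(OC)c1 | intermediate
23 | 2-{2-[3,5-dimethoxy-4-(3,4,5-trimethoxyphenoxy)phenoxy]-3,5-dimethoxyphenoxy}-1,3-dimethoxy-5-(2,4,6-trimethoxyphenoxy)benzene | COc1cc(OC)c(Oc2cc(OC)c(Oc3cc(OC)cc(OC)c3Oc3cc(OC)c(Oc4cc(OC)c(OC)c(OC)c4)c(OC)c3)c(OC)c2)c(OC)c1 | intermediate
24 | 2-(4-{2-[3,5-dihydroxy-4-(3,4,5-trihydroxyphenoxy)phenoxy]-3,5-dihydroxyphenoxy}-3,5-dihydroxyphenoxy)benzene-1,3,5-triol (CNP0227069.0) | Oc1cc(O)c(Oc2cc(O)c(Oc3cc(O)cc(O)c3Oc3cc(O)c(Oc4cc(O)c(O)c(O)c4)c(O)c3)c(O)c2)c(O)c1 | target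

**Step count**
Total: 13 steps. Longest linear sequence: 11 steps (steps 1–7, 9, 10, 12, 13).

**Steps most likely to fail**

Step 4 (proposed new method). The cross-condensation may lose to self-condensation of the acetonedicarboxylate, to deactivation of the malonate by enolisation, or to ring closure through enol oxygen. The fallback makes the ether between ring A and ring B by known copper catalysis instead of building ring A. It sets out from 20, which is benzylated (BnBr, K2CO3, DMF, 60 °C) to 2-(benzyloxy)-5-bromo-1,3-dimethoxybenzene F1. Ullmann coupling of F1 with commercial 2,4,6-trimethoxyphenol (CuI, picolinic acid, K3PO4, DMSO, 100 °C; hindered phenol, aryl bromide without ortho substituents) comes back to the route at 12.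

Step 9. Addition of the di-ortho-substituted phenoxide to a fluoroarene whose formyl activation is weakened by two methoxy donors may be too slow, so that oxidative decay of the phenoxide at 110 °C takes over. The fallback brings ring C in as a quinone and sets out from 13. Its potassium phenoxide (K2CO3, MeCN, 0 °C) should displace bromide from 2-bromo-6-methoxy-1,4-benzoquinone F2 (Teuber oxidation of commercial 2-bromo-6-methoxyphenol with K2NO(SO3)2) by conjugate addition–elimination, a known reaction of haloquinones with phenoxides, to give 2-[2,6-dimethoxy-4-(2,4,6-trimethoxyphenoxy)phenoxy]-6-methoxy-1,4-benzoquinone F3. Reduction with Na2S2O4 (EtOAc–H2O, rt) gives 2-[2,6-dimethoxy-4-(2,4,6-trimethoxyphenoxy)phenoxy]-6-methoxybenzene-1,4-diol F4. Methylation with MeI (1 equiv) and K2CO3 in acetone should occur at the hydroxyl with two free ortho positions, the other being shielded by a methoxy and the aryloxy group, and comes back to the route at 19.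

Step 12. Copper-mediated C–O bond formation at the di-ortho-substituted, easily oxidised phenol may stall at 100 °C, leaving hydrodebromination of the bromide and oxidation of the phenol as the main processes. The fallback inverts the polarity of the D–E partner and forms the ether oxidatively at room temperature. It sets out from 22: bromine–lithium exchange (n-BuLi, THF, −78 °C), B(OiPr)3, then aq. HCl gives [3,5-dimethoxy-4-(3,4,5-trimethoxyphenoxy)phenyl]boronic acid F5. Chan–Lam coupling of F5 with 19 (Cu(OAc)2, pyridine, 4 Å molecular sieves, CH2Cl2, O2, rt), which accepts di-ortho-substituted phenols when the boronic acid has no ortho substituent, comes back to the route at 23.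

**Further compounds**
F1 | step 4 | 2-(benzyloxy)-5-bromo-1,3-dimethoxybenzene | COc1cc(Br)cc(OC)c1OCc1ccccc1
F2 | step 9 | 2-bromo-6-methoxy-1,4-benzoquinone | COC1=CC(=O)C=C(Br)C1=O
F3 | step 9 | 2-[2,6-dimethoxy-4-(2,4,6-trimethoxyphenoxy)phenoxy]-6-methoxy-1,4-benzoquinone | COC1=CC(=O)C=C(Oc2c(OC)cc(Oc3c(OC)cc(OC)cc3OC)cc2OC)C1=O
F4 | step 9 | 2-[2,6-dimethoxy-4-(2,4,6-trimethoxyphenoxy)phenoxy]-6-methoxybenzene-1,4-diol | COc1cc(O)cc(Oc2c(OC)cc(Oc3c(OC)cc(OC)cc3OC)cc2OC)c1O
F5 | step 12 | [3,5-dimethoxy-4-(3,4,5-trimethoxyphenoxy)phenyl]boronic acid | COc1cc(B(O)O)cc(OC)c1Oc1cc(OC)c(OC)c(OC)c1
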